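## Retrosynthetic overview
1. The target is an all-trans 1-aryltetralin of the isolariciresinol type. It comes from global hydrogenolysis of a tetra-benzyl-protected precursor: two aryl benzyl ethers and two benzyl carbonates.
2. The tetralin ring is formed last. A C2-symmetric (S,S)-dibenzylbutane-1,4-diol bis-carbonate undergoes DDQ hydride abstraction at one of its two homotopic benzylic CH2 groups. The other arene closes the ring through its carbon para to OMe, which breaks the C2 symmetry and sets C1 trans to C2.
3. The (S,S)-dibenzylbutanediol comes from oxidative homocoupling of the Evans imide enolate of O-benzyl dihydroferulic acid, followed by reductive removal of the auxiliary.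
4. The starting materials are dihydroferulic acid (a vanillin-derived feedstock) and (R)-4-benzyloxazolidin-2-one.

Assumptions:
- The target is the all-trans (1R,2S,3S) isomer, as read from the SMILES.
- The enolate homocoupling follows Evans alkylation face selectivity, so the (R)-auxiliary gives (S,S).

## Forward route

**Step 1**
Reactants: 1 (3-(4-hydroxy-3-methoxyphenyl)propanoic acid)
Product: 2 (3-(4-benzyloxy-3-methoxyphenyl)propanoic acid)
Conditions: BnBr (2.3 equiv), K2CO3, DMF, rt; then aq. NaOH, MeOH/THF, 50 °C; then HCl workup (one pot)
Reagents that add atoms: benzyl bromide, BrCc1ccccc1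
Why: Double Williamson benzylation gives the benzyl ether and benzyl ester, and the ester is then saponified. The phenol is thus masked as a hydrogenolyzable ether that survives DDQ. No stereocenters are involved.

**Step 2**
Reactants: 2 (3-(4-benzyloxy-3-methoxyphenyl)propanoic acid); 3 ((R)-4-benzyloxazolidin-2-one)
Product: 4 (N-acyl imide)
Conditions: PivCl, Et3N, THF, −20 °C to 0 °C; then 3, LiCl, rt
Reagents that add atoms: none (pivaloyl is lost as pivalic acid)
Why: Mixed-anhydride N-acylation (Evans) attaches the chiral auxiliary that will control both α-stereocenters.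

**Step 3**
Reactants: 4 (two molecules of 4 couple, 2 × 4 − 2 H → 5)
Product: 5 ((2S,3S)-bis-imide, C2-symmetric dimer)
Conditions: NaHMDS (1.1 equiv per 4), THF, −78 °C, 45 min; then Fe(acac)3 (1.2 equiv per 4), −78 °C to 0 °C
Reagents that add atoms: none (NaHMDS and Fe(acac)3 act only as base and one-electron oxidant; the product is the dimer of 4 minus two H)
Why: This is oxidative enolate homocoupling (Evans/Baran type) of chelated Z-sodium enolates. Each α-carbon reacts on the face opposite the auxiliary benzyl group, as in Evans alkylation, which sets the like-(S,S) dimer. The minor unlike diastereomer is removed by chromatography.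

**Step 4**
Reactants: 5
Product: 6 ((2S,3S)-2,3-bis(4-benzyloxy-3-methoxybenzyl)butane-1,4-diol)
Conditions: LiBH4, MeOH (2 equiv), Et2O/THF, 0 °C to rt
Reagents that add atoms: none (hydride only; the auxiliary 3 is released and recovered)
Why: Reductive cleavage of the exocyclic imide C=O releases the diol and recovers 3. The stereocenters are not epimerized under these mild conditions.

**Step 5**
Reactants: 6
Product: 7 (bis-benzyl carbonate of 6)
Conditions: CbzCl (2.5 equiv), pyridine, DMAP (cat.), CH2Cl2, 0 °C to rt
Reagents that add atoms: benzyl chloroformate, ClC(=O)OCc1ccccc1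
Why: Carbonate formation blocks the primary OH groups, which would otherwise trap the benzylic cation as a tetrahydrofuran (lariciresinol-type). The carbonates survive TFA and DDQ and are removed together with the benzyl ethers by hydrogenolysis.

**Step 6**
Reactants: 7
Product: 8 (all-trans aryltetralin bis-carbonate, tetra-benzyl protected)
Conditions: DDQ (1.1 equiv), CH2Cl2/TFA 10:1, 0 °C to rt, dark, stop at ~full conversion
Reagents that add atoms: none
Why: Proposed new method: DDQ abstracts hydride from one of the two homotopic p-alkoxybenzylic CH2 groups, giving a p-benzyloxybenzyl cation. The second arene attacks through C6 (para to OMe, ortho to its own CH2) in a 6-membered-ring closure, and loss of H+ rearomatizes it. The closest known chemistry is DDQ-mediated benzylic cross-dehydrogenative coupling and acid-promoted quinone-methide cyclization of dibenzylbutanes to aryltetralins. C2 symmetry makes either CH2 give the same product, so the desymmetrization has no regiochemical ambiguity. In the chair-like transition state the incoming aryl group and both CH2OCbz groups are pseudo-equatorial. This gives the new C1 (R) trans to C2, while C2 and C3 (S,S) are untouched.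

**Step 7**
Reactants: 8
Product: 9 (target)
Conditions: H2 (1 atm), 10% Pd/C, EtOAc/MeOH, rt
Reagents that add atoms: none
Why: Hydrogenolysis cleaves both aryl benzyl ethers and both benzyl carbonates (loss of toluene and CO2), liberating the two phenols and the two primary alcohols. Only O–CH2Ph bonds break, so none of the three ring stereocenters is affected.

## Compound list
1 | 3-(4-hydroxy-3-methoxyphenyl)propanoic acid | COc1cc(CCC(=O)O)ccc1O | starting material
2 | 3-(4-benzyloxy-3-methoxyphenyl)propanoic acid | COc1cc(CCC(=O)O)ccc1OCc1ccccc1 | intermediate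
3 | (R)-4-benzyloxazolidin-2-one | O=C1N[C@H](Cc2ccccc2)CO1 | starting material
4 | (R)-4-benzyl-3-[3-(4-benzyloxy-3-methoxyphenyl)propanoyl]oxazolidin-2-one | COc1cc(CCC(=O)N2C(=O)OC[C@H]2Cc2ccccc2)ccc1OCc1ccccc1 | intermediate
5 | (2S,3S)-1,4-bis[(R)-4-benzyl-2-oxooxazolidin-3-yl]-2,3-bis(4-benzyloxy-3-methoxybenzyl)butane-1,4-dione | O=C(N1C(=O)OC[C@H]1Cc1ccccc1)[C@@H](Cc1ccc(OCc2ccccc2)c(OC)c1)[C@H](Cc1ccc(OCc2ccccc2)c(OC)c1)C(=O)N1C(=O)OC[C@H]1Cc1ccccc1 | intermediate
6 | (2S,3S)-2,3-bis(4-benzyloxy-3-methoxybenzyl)butane-1,4-diol | OC[C@@H](Cc1ccc(OCc2ccccc2)c(OC)c1)[C@@H](CO)Cc1ccc(OCc2ccccc2)c(OC)c1 | intermediate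
7 | bis(benzyl carbonate) of 6 | O=C(OCc1ccccc1)OC[C@@H](Cc1ccc(OCc2ccccc2)c(OC)c1)[C@@H](COC(=O)OCc1ccccc1)Cc1ccc(OCc2ccccc2)c(OC)c1 | intermediate
8 | (1R,2S,3S)-1-(4-benzyloxy-3-methoxyphenyl)-7-benzyloxy-6-methoxytetralin-2,3-diyl-dimethanol bis(benzyl carbonate) | COc1cc([C@@H]2c3cc(OCc4ccccc4)c(OC)cc3C[C@H](COC(=O)OCc4ccccc4)[C@H]2COC(=O)OCc2ccccc2)ccc1OCc1ccccc1 | intermediate
9 | (1R,2S,3S)-1-(4-hydroxy-3-methoxyphenyl)-7-hydroxy-6-methoxy-2,3-bis(hydroxymethyl)tetralin (isolariciresinol-type, all-trans) | COc1cc([C@@H]2c3cc(O)c(OC)cc3C[C@H](CO)[C@H]2CO)ccc1O | target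

**Total steps:** 7
**Longest linear sequence:** 7 (from 1)

## Three steps most likely to fail
1. **Step 6 (DDQ desymmetrizing cyclization).** Risks are over-oxidation of the doubly benzylic C1–H to a dihydronaphthalene or arylnaphthalene, competing hydride abstraction from the O-benzyl groups, and ipso or eight-membered biaryl closure.
   Fallback: a biomimetic quinone-methide route. Debenzylate the aryl ethers of a diacetate analogue of 6, oxidize one phenol with Ag2O to the p-quinone methide, and cyclize with acid.
2. **Step 3 (enolate homocoupling).** Risks are low dr and yield, and the facial-selectivity assignment may be reversed. If reversed, switch to the (S)-auxiliary.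
   Fallback: a stepwise route. Do an Evans alkylation of the imide enolate with tert-butyl bromoacetate, then a trans-selective ester-enolate benzylation with 4-benzyloxy-3-methoxybenzyl bromide. Convert the product to the diol, and desymmetrize as before.
3. **Step 4 (LiBH4 cleavage of the hindered bis-imide).** Risks are incomplete reduction and endocyclic ring-opening of the oxazolidinone.
   Fallback: transesterify with MeOMgBr to the dimethyl succinate, then reduce with LiAlH4 or DIBAL to diol 6, so the imide is never reduced directly.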